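## The problem

Target 28 joins two units of one terpenoid family through an ester. In the lactone half, cyclohexane ring A (C1–C6; isopropyl on C1, carbinol carbon C4, ring-fusion carbons C5 and C6) is cis-fused to the seven-membered lactone ring B (C5–C7(=O)–O8–C9–C10=C11–C6), which carries the free carboxyl C12 on C10; the CH2O carbon C13 on C4 is acylated by the other half. The acyl half has the same locants primed: cyclohexene ring C (C1′–C6′, C4′=C5′, hydroxymethyl C13′ on C4′, no C7′) bears on C6′ an (E)-2-(hydroxymethyl)propenoyl arm C11′=C10′(C9′H2OH)–C12′. Six stereocentres must be set (1S,4R,5S,6R in ring A; 1′S,6′S in ring C): C1/C6 trans, C5/C6 cis, O4 cis to C7, and the same absolute sense at C1′/C6′, so one source of chirality can serve both halves. C1 can steer bond formation at the neighbouring C6, but the cis C5/C6 pair is the less stable arrangement (C7 axial) and lies α to carbonyl groups, and C4 is a fully substituted carbinol that can only be set by face-selective addition to a C4 ketone. The fragile parts are the 2-(acyloxymethyl)acrylate of ring B (allylic ester and Michael acceptor), the β-hydroxy lactone (retro-aldol, dehydration), the skipped diene around C6′, and three ester-type C–O bonds beside one free acid, which rules out hydrolytic unmasking of C12 at the end. The feature that opens the route is that C7 on C5 and C11 on C6 are cis and can be bonded to each other: as a cis-fused cyclobutane they freeze C5, hold the C5–C7 bond axial beside C4, and so make the two faces of a C4 ketone different. A second useful feature is that ring C is formally ring A after loss of C7 as CO2 with opening of a C4/C13 epoxide toward C5, so one advanced intermediate can feed both halves.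

## Retrosynthesis

**C12 unmasking and the C13–O bond (28 ⇐ 27 ⇐ 22 + 26).** The free acid is kept as a 2-(trimethylsilyl)ethyl ester until the last step (27), because fluoride removes it without touching the lactone or the C13 ester. The inter-half ester is cut at the alkyl C13–O bond, not at the acyl C–O bond. This gives epoxy lactone 22 and dihydroxy acid 26, two fragments of similar size. The neighbouring cut (acylation of a C4/C13 diol) would need the tertiary alcohol to be freed and protected through the whole sequence. The epoxide does that job for nothing and is what the key step delivers. The forward reaction must be an SN2 opening at the unsubstituted C13 so that the C4–O bond, and hence C4, is untouched.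

**Ring B (22 ⇐ 20 ⇐ 19).** The lactone is cut at C7–O8 to hydroxy acid 20, which comes from its 4-methoxybenzyl ether 19. Cutting C10=C11 inside the ring instead is discussed below. The C7–O8 cut is preferred here because the open-chain acid 19 is also the precursor of the acyl half. The forward step is a seven-membered lactonisation helped by the cis C5/C6 substituents and the E alkene (C9 cis to C6).

**Ring C from ring A (26 ⇐ 25 ⇐ 24 ⇐ 19).** Acid 26 is traced through protected forms 25 and 24 back to the same seco acid 19. Retrosynthetically, CO2 is added across C4′=C5′ and O13′ is closed onto C4′. Forward, decarboxylation at C5 generates a radical beside the epoxide, which opens to the allylic alcohol. An independent synthesis of ring C would have to olefinate a β,γ-unsaturated aldehyde on C6′, which is prone to conjugation and epimerisation. Here the olefination is finished before the ring alkene exists.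

**The arm (19 ⇐ 13 + 18; 18 ⇐ 15 + 16; 15 ⇐ 14).** C10=C11 is cut by a phosphonate olefination between aldehyde acid 13 and phosphonate 18, which brings C9 (as a 4-methoxybenzyl ether), C10 and C12 (as the silylethyl ester). Reagent 18 comes from phosphonoacetate 15 and formaldehyde 16, and 15 from acid 14. One reagent serves both halves. The forward step must give the E alkene and must not epimerise C6.

**Reconnection of C7 and C11 (13 ⇐ 11 ⇐ 10 ⇐ 9).** The 1,4-related acid and aldehyde carbons are joined retrosynthetically into a cyclobutanone 10 (through silyl enol ether 11), itself the ozonolysis product of methylenecyclobutane 9. A haloform-type opening after α,α-dihalogenation would give the same oxidation pattern but generates hydrogen halide beside the epoxide. Enol silylation and ozonolysis are neutral. The forward demand is regioselective enolisation toward C11.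

**The carbinol carbon (9 ⇐ 6 + 7).** The C4–C13 and C13–O bonds of the spiro-epoxide are cut to ketone 6 and the sulfonium salt 7. This is the strategic cut: it removes the only stereocentre that no neighbour can set by equilibration. It is made while C5 is locked in the four-membered ring, so ylide attack anti to the axial C5–C7 bond is the only open path.

**The cyclobutane and the chiral start (6 ⇐ 4 + 5; 4 ⇐ 3 ⇐ 1 + 2).** The C5–C7 and C6–C11 bonds are cut by a retro-[2+2] to (S)-cryptone 4 and allene 5. Enone 4 comes from keto aldehyde 3 by aldol condensation, and 3 from aldehyde 1 and enone 2 by a catalytic asymmetric Michael addition. This one catalytic step provides C1 and, through 19, C1′.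

## Roads not taken

**Alternative 1: one cyclohexene from an asymmetric Diels–Alder reaction.** The cut is through C1–C6 and C2–C3 of the six-membered ring. Diene A1 and an activated acrylate ester would combine under a chiral oxazaborolidinium Lewis acid to give the cis (endo) cyclohexene ester A2.
- Merits: absolute configuration comes from a catalyst and does not depend on photochemical face selectivity. A2 already has the ring C alkene and both CH2O carbons, so for the acyl half this road is probably shorter than the thirteen-step branch proposed here.
- Weak points: the ester on C1 must be epimerised (the endo adduct is cis, the target trans) and then turned into an isopropyl group. For the lactone half, a carboxyl on C5 and a hydroxyl on C4 must be added cis across a trisubstituted alkene with the right facial sense, for which there is no short, reliable method.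
- Comparison: the chosen plan sets C5, C6, C7 and C11 in one photocycloaddition and C4 in the next step, and derives ring C from ring A in one fragmentation. That is what it sets against the better start of A2 for ring C.

**Alternative 2: iodo-β-lactonisation.** The cut is the C4–O bond, made from the C7 carboxyl. Acid A3, with an exocyclic C4=C13 alkene, would close under an electrophilic iodine source and bicarbonate to the cis-fused β-lactone A4 with an iodomethyl group on C4.
- Merits: the oxygen is delivered intramolecularly and can only arrive cis to C7. The certainty at C4 is higher than in a substrate-controlled ylide addition, and in this respect the road is better than the chosen one.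
- Weak points: the price is paid at C13. A neopentyl iodide beside an electrophilic β-lactone must be displaced by the acyl-half carboxylate, which is harder than opening an epoxide. The β-lactone then has to be traded for the seven-membered lactone, and A3 is a β,γ-unsaturated acid that can slip into conjugation.
- Comparison: the chosen plan introduces C13 and the oxygen in one step and leaves C13 as the reactive end of an epoxide that also protects the tertiary alcohol.

**Alternative 3: ring-closing metathesis of ring B.** The cut is C10=C11. Diene ester A5 (vinyl on C6, 2-(acyloxymethyl)acrylate on C7) would close to A6, which is the same compound as 22.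
- Merits: the ring enforces the alkene geometry, no protecting group is needed on O9, and ring closure and alkene formation are one step. Three operations from 13 (carboxylate alkylation, methylenation, metathesis) match the three used here (olefination, ether cleavage, lactonisation). For ring B alone this road is at least as good.
- Weak points: the closure joins a 1,1-disubstituted, electron-poor alkene to an alkene beside a stereocentre and is expected to need forcing conditions. It also gives no open-chain E acrylate, so the acyl half would need its own olefination.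
- Comparison: the chosen plan offers intermediate 19, which is the branching point for both halves.

Key step: step 4

Remark on the chemistry: aldehyde acid 13 is written in its open form; it is assumed to rest mainly as the cis-fused hydroxy-γ-lactone tautomer and to react through the open carboxylate under the basic conditions of step 10.

## Route

Step 1
Reactants: 1 3-methylbutanal; 2 but-3-en-2-one
Product: 3 (2S)-5-oxo-2-(propan-2-yl)hexanal
Conditions: (S)-2-[methoxy(diphenyl)methyl]pyrrolidine (5 mol%), ethyl 3,4-dihydroxybenzoate (20 mol%), neat, 4 °C
Reagents that add atoms: none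
Why: Enamine-catalysed Michael addition; the E enamine of 1 is shielded on one face by the diphenyl(methoxy)methyl group, so 2 adds to the open face and the new stereocentre (C1 of the target) should be S.

Step 2
Reactants: 3 (2S)-5-oxo-2-(propan-2-yl)hexanal
Product: 4 (4S)-4-(propan-2-yl)cyclohex-2-en-1-one [(S)-cryptone]
Conditions: LiOH, i-PrOH, rt
Reagents that add atoms: none
Why: Intramolecular aldol condensation (6-enolexo attack of the methyl ketone enolate on the aldehyde, then E1cB loss of water); mild hydroxide at room temperature should keep enolisation toward the stereocentre slower than cyclisation, so the S configuration is carried into the enone.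

Step 3
Reactants: 4 (S)-cryptone; 5 propa-1,2-diene
Product: 6 (1R,5S,6S)-8-methylidene-5-(propan-2-yl)bicyclo[4.2.0]octan-2-one (cis-fused; four-membered ring anti to the isopropyl group)
Conditions: 5 (excess), hν (medium-pressure mercury lamp, Pyrex filter), THF, −78 °C
Reagents that add atoms: none
Why: Enone–allene [2+2] photocycloaddition through the enone triplet; the central allene carbon bonds to C5 (α) and a terminal one to C6 (β), the new C6–C11 bond should form anti to the isopropyl group on C1, and the cis ring fusion is the stable one (a trans-fused by-product would epimerise at C5 on basic alumina); a minor syn isomer, if formed, would be removed here.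

Step 4
Reactants: 6 (1R,5S,6S)-8-methylidene-5-(propan-2-yl)bicyclo[4.2.0]octan-2-one; 7 trimethylsulfonium iodide
Product: 9 (1R,2R,5S,6S)-8-methylidene-5-(propan-2-yl)spiro[bicyclo[4.2.0]octane-2,2′-oxirane] (epoxide oxygen cis and C13 trans to C7), via sulfonium betaine 8 (not isolated)
Conditions: 7, KN(SiMe3)2, THF, −10 °C; then 6, −10 → 0 °C
Reagents that add atoms: none
Why: Corey–Chaykovsky epoxidation: KN(SiMe3)2 deprotonates 7 to dimethylsulfonium methylide, which adds irreversibly to the C4 carbonyl (new C4–C13 bond) to give betaine 8, and the alkoxide then displaces dimethyl sulfide from C13 in a 3-exo-tet closure that forms the C13–O bond and the oxirane ring. The closest known reaction type is the kinetically controlled methylene transfer from unstabilised sulfonium ylides to α-substituted cyclohexanones, which delivers CH2 along the axial trajectory. In 6 the isopropyl group and the C6–C11 bond are equatorial, so the C5–C7 bond of the cis-fused cyclobutane is axial; equatorial approach is blocked by this bond and the methylenecyclobutane behind it, whereas axial approach anti to C5–C7 meets only the axial hydrogens on C2 and C6. The new stereocentre C4 is therefore controlled by C5 (relayed from C1 through the photoadduct): C13 should end trans and the oxygen cis to C7 (4R in target locants). The step needs facial selectivity at C4 and chemoselectivity for addition over enolisation of the β,γ-unsaturated ketone; the first is secured by the locked ring fusion, the second by low temperature, irreversible addition and the absence of excess base. C5 cannot be lost because the trans-fused bicyclo[4.2.0]octanone is the less stable epimer, and the exocyclic alkene is inert to the ylide.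

Step 5
Reactants: 9 spiro-epoxide
Product: 10 5-(propan-2-yl)spiro[bicyclo[4.2.0]octane-2,2′-oxiran]-8-one (cyclobutanone; stereocentres as in 9)
Conditions: O3, CH2Cl2/MeOH, NaHCO3, −78 °C; then Me2S, −78 °C → rt
Reagents that add atoms: ozone, [O-][O+]=O
Why: Ozonolysis of the only alkene, a 1,1-disubstituted one, with reductive work-up; the epoxide is inert to ozone and the bicarbonate buffer keeps the medium neutral.

Step 6
Reactants: 10 spiro-epoxy cyclobutanone
Product: 11 trimethylsilyl enol ether of 10 (C7(OSiMe3)=C11; stereocentres as in 9)
Conditions: LiN(i-Pr)2, Me3SiCl (in situ quench), THF, −78 °C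
Reagents that add atoms: chlorotrimethylsilane, C[Si](C)(C)Cl
Why: Kinetic enolisation at the unhindered C11 methylene with immediate silylation; deprotonation at the ring-fusion carbon C5 would place a double bond at the bridgehead of the bicycle and is disfavoured, which also protects the β-epoxide from E1cB opening.

Step 7
Reactants: 11 trimethylsilyl enol ether
Product: 13 aldehyde acid (ring A with the spiro-epoxide at C4, CO2H on C5, CHO on C6; C5/C6 cis, C6 trans to isopropyl), via trimethylsilyl ester 12 (not isolated)
Conditions: O3, CH2Cl2, −78 °C; Me2S; then pH 7 phosphate buffer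
Reagents that add atoms: ozone, [O-][O+]=O
Why: Ozonolysis of a silyl enol ether cleaves C7=C11 to the silyl ester (C7) and the aldehyde (C11), and the silyl ester hydrolyses on work-up; C5 and C6 are never deprotonated, so the cis relationship fixed in the cyclobutane is retained.

Step 8
Reactants: 14 2-(diethoxyphosphoryl)acetic acid
Product: 15 2-(trimethylsilyl)ethyl 2-(diethoxyphosphoryl)acetate
Conditions: 2-(trimethylsilyl)ethanol, DCC, DMAP (cat.), CH2Cl2, 0 °C → rt
Reagents that add atoms: 2-(trimethylsilyl)ethanol, C[Si](C)(C)CCO
Why: Steglich esterification of an unhindered acid with a primary alcohol.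

Step 9
Reactants: 15 2-(trimethylsilyl)ethyl 2-(diethoxyphosphoryl)acetate; 16 formaldehyde (as paraformaldehyde)
Product: 18 2-(trimethylsilyl)ethyl 2-(diethoxyphosphoryl)-3-[(4-methoxyphenyl)methoxy]propanoate (racemic), via 2-phosphonoacrylate 17 (not isolated)
Conditions: (CH2O)n, piperidine (cat.), 4-methoxybenzyl alcohol (3 equiv), THF, 65 °C
Reagents that add atoms: 4-methoxybenzyl alcohol, COc1ccc(CO)cc1
Why: Knoevenagel condensation with formaldehyde gives the 2-phosphonoacrylate, a strong Michael acceptor that captures the alcohol by oxa-Michael addition, as methanol does in the standard preparation of 2-phosphonoacrylates; the stereocentre formed is lost in step 10.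

Step 10
Reactants: 13 aldehyde acid; 18 phosphonate
Product: 19 seco acid (ring A with the spiro-epoxide at C4, CO2H on C5, and on C6 the arm (E)-CH=C(CH2O-4-methoxybenzyl)CO2CH2CH2SiMe3)
Conditions: NaH, THF, 0 °C → rt; NaH2PO4 (aq) work-up
Reagents that add atoms: none
Why: Horner–Wadsworth–Emmons olefination of the sodium salt of 13 (open aldehyde form) with the anion of 18; α-branched aldehydes and α-substituted phosphonoacetates give the trisubstituted alkene with the ester trans to the aldehyde substituent (E), which places C9 cis to C6 as both halves need, and the carboxylate at C7 cannot enolise, so C5 is safe.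

Step 11
Reactants: 19 seco acid
Product: 20 hydroxy acid (as 19 with free C9–OH)
Conditions: DDQ, CH2Cl2/pH 7 buffer, 0 °C → rt
Reagents that add atoms: none
Why: Oxidative cleavage of the 4-methoxybenzyl ether under buffered, neutral conditions that leave the acid-labile epoxide and the silylethyl ester intact.

Step 12
Reactants: 20 hydroxy acid
Product: 22 epoxy lactone (rings A and B with the spiro-epoxide at C4 and the 2-(trimethylsilyl)ethyl ester at C12), via mixed anhydride 21 (not isolated)
Conditions: 2-methyl-6-nitrobenzoic anhydride, DMAP, CH2Cl2 (2 mM, slow addition), rt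
Reagents that add atoms: none
Why: Shiina lactonisation: the mixed anhydride is taken up by DMAP and attacked by O9–H in a seven-membered closure pre-organised by the cis C5/C6 substituents and the E alkene; the hindered aroyl anhydride does not acylate O9, and room temperature limits enolisation at C5.

Step 13
Reactants: 19 seco acid
Product: 24 2-(trimethylsilyl)ethyl (2E)-3-[(1S,6S)-3-(hydroxymethyl)-6-(propan-2-yl)cyclohex-2-en-1-yl]-2-{[(4-methoxyphenyl)methoxy]methyl}prop-2-enoate, via thiohydroxamate ester 23 (not isolated)
Conditions: N-hydroxypyridine-2-thione, DCC, DMAP (cat.), CH2Cl2, 0 °C, dark; then t-BuSH (excess), hν (tungsten lamp), 0 °C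
Reagents that add atoms: none
Why: Barton reductive decarboxylation: the C5 radical is an oxiranylcarbinyl radical and opens the epoxide by C4–O scission faster than it is reduced, as in radical deoxygenations of epoxy alcohols, and the allyloxy radical takes hydrogen from the thiol; C7 is lost, C4′=C5′ is formed and O13′–H is freed in one operation, with C1′ and C6′ untouched.

Step 14
Reactants: 24 allylic alcohol
Product: 25 2-(trimethylsilyl)ethyl (2E)-2-(hydroxymethyl)-3-[(1S,6S)-3-(hydroxymethyl)-6-(propan-2-yl)cyclohex-2-en-1-yl]prop-2-enoate
Conditions: DDQ, CH2Cl2/pH 7 buffer, 0 °C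
Reagents that add atoms: none
Why: Oxidative cleavage of the 4-methoxybenzyl ether, which is much faster than oxidation of the primary allylic alcohol when the reagent is used in slight excess at 0 °C.

Step 15
Reactants: 25 diol ester
Product: 26 (2E)-2-(hydroxymethyl)-3-[(1S,6S)-3-(hydroxymethyl)-6-(propan-2-yl)cyclohex-2-en-1-yl]prop-2-enoic acid
Conditions: Bu4NF, THF, 0 °C → rt; NaH2PO4 (aq) work-up
Reagents that add atoms: none
Why: Fluoride attacks silicon and the 2-(trimethylsilyl)ethyl ester fragments to the carboxylate, ethene and Me3SiF; no hydrolytic conditions are applied to the skipped diene.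

Step 16
Reactants: 22 epoxy lactone; 26 acyl-half acid
Product: 27 2-(trimethylsilyl)ethyl ester of the target (C12 ester; all hydroxyl groups free)
Conditions: 26 (1.5 equiv), Cs2CO3 (0.3 equiv), DMF, 60 °C
Reagents that add atoms: none
Why: Base-catalysed addition of a carboxylic acid to an epoxide: the caesium carboxylate of 26 opens the oxirane by SN2 attack at the unsubstituted C13, so the C4–O bond and its configuration are retained; the excess acid protonates the tertiary alkoxide at once and the primary alcohols of 26 are not ionised.

Step 17
Reactants: 27 silylethyl ester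
Product: 28 target, CNP0361406.4 (1S,4R,5S,6R,1′S,6′S; C10′=C11′ E, in the locants defined above)
Conditions: (Me2N)3S+ Me3SiF2−, DMF, 0 °C → rt; NH4Cl (aq) work-up
Reagents that add atoms: none
Why: Fluoride-induced fragmentation of the 2-(trimethylsilyl)ethyl ester frees the C12 carboxyl without hydrolysis, so the lactone, the C13 ester and the β-hydroxy lactone are left alone.

## Compound list

1 | 3-methylbutanal | CC(C)CC=O | starting material
2 | but-3-en-2-one | CC(=O)C=C | starting material
3 | (2S)-5-oxo-2-(propan-2-yl)hexanal | CC(C)[C@@H](C=O)CCC(C)=O | intermediate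
4 | (4S)-4-(propan-2-yl)cyclohex-2-en-1-one, (S)-cryptone | CC(C)[C@@H]1CCC(=O)C=C1 | intermediate
5 | propa-1,2-diene (allene) | C=C=C | starting material
6 | (1R,5S,6S)-8-methylidene-5-(propan-2-yl)bicyclo[4.2.0]octan-2-one | CC(C)[C@@H]1CCC(=O)[C@H]2C(=C)C[C@@H]12 | intermediate
7 | trimethylsulfonium iodide | C[S+](C)C.[I-] | starting material
8 | sulfonium betaine from 6 (C4 alkoxide, CH2S+Me2 on C4, trans to C7) | CC(C)[C@@H]1CC[C@]([O-])(C[S+](C)C)[C@H]2C(=C)C[C@@H]12 | intermediate
9 | (1R,2R,5S,6S)-8-methylidene-5-(propan-2-yl)spiro[bicyclo[4.2.0]octane-2,2′-oxirane] | CC(C)[C@@H]1CC[C@]3(CO3)[C@H]2C(=C)C[C@@H]12 | intermediate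
10 | 5-(propan-2-yl)spiro[bicyclo[4.2.0]octane-2,2′-oxiran]-8-one, stereocentres as in 9 | CC(C)[C@@H]1CC[C@]3(CO3)[C@H]2C(=O)C[C@@H]12 | intermediate
11 | trimethylsilyl enol ether of 10 (C7(OSiMe3)=C11) | CC(C)[C@@H]1CC[C@]3(CO3)[C@H]2C(O[Si](C)(C)C)=C[C@@H]12 | intermediate
12 | trimethylsilyl ester of aldehyde acid 13 | CC(C)[C@@H]1CC[C@]2(CO2)[C@@H](C(=O)O[Si](C)(C)C)[C@H]1C=O | intermediate
13 | aldehyde acid: spiro-epoxide at C4, CO2H on C5, CHO on C6 (C5/C6 cis, trans to isopropyl) | CC(C)[C@@H]1CC[C@]2(CO2)[C@@H](C(=O)O)[C@H]1C=O | intermediate
14 | 2-(diethoxyphosphoryl)acetic acid | OC(=O)CP(=O)(OCC)OCC | starting material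
15 | 2-(trimethylsilyl)ethyl 2-(diethoxyphosphoryl)acetate | C[Si](C)(C)CCOC(=O)CP(=O)(OCC)OCC | intermediate
16 | formaldehyde (used as paraformaldehyde) | C=O | starting material
17 | 2-(trimethylsilyl)ethyl 2-(diethoxyphosphoryl)prop-2-enoate | C=C(C(=O)OCC[Si](C)(C)C)P(=O)(OCC)OCC | intermediate
18 | 2-(trimethylsilyl)ethyl 2-(diethoxyphosphoryl)-3-[(4-methoxyphenyl)methoxy]propanoate (racemic) | COc1ccc(COCC(C(=O)OCC[Si](C)(C)C)P(=O)(OCC)OCC)cc1 | intermediate
19 | seco acid: spiro-epoxide at C4, CO2H on C5, (E)-CH=C(CH2O-4-methoxybenzyl)CO2CH2CH2SiMe3 on C6 | CC(C)[C@@H]1CC[C@]2(CO2)[C@@H](C(=O)O)[C@H]1/C=C(\COCc3ccc(OC)cc3)C(=O)OCC[Si](C)(C)C | intermediate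
20 | hydroxy acid: as 19 with free C9–OH | CC(C)[C@@H]1CC[C@]2(CO2)[C@@H](C(=O)O)[C@H]1/C=C(\CO)C(=O)OCC[Si](C)(C)C | intermediate
21 | mixed anhydride of 20 with 2-methyl-6-nitrobenzoic acid | CC(C)[C@@H]1CC[C@]2(CO2)[C@@H](C(=O)OC(=O)c3c(C)cccc3[N+](=O)[O-])[C@H]1/C=C(\CO)C(=O)OCC[Si](C)(C)C | intermediate
22 | epoxy lactone: rings A and B, spiro-epoxide at C4, 2-(trimethylsilyl)ethyl ester at C12 | CC(C)[C@@H]1CC[C@]2(CO2)[C@H]3C(=O)OCC(C(=O)OCC[Si](C)(C)C)=C[C@@H]13 | intermediate
23 | N-acyloxypyridine-2-thione (thiohydroxamate) ester of 19 | CC(C)[C@@H]1CC[C@]2(CO2)[C@@H](C(=O)On3ccccc3=S)[C@H]1/C=C(\COCc3ccc(OC)cc3)C(=O)OCC[Si](C)(C)C | intermediate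
24 | 2-(trimethylsilyl)ethyl (2E)-3-[(1S,6S)-3-(hydroxymethyl)-6-(propan-2-yl)cyclohex-2-en-1-yl]-2-{[(4-methoxyphenyl)methoxy]methyl}prop-2-enoate | C[Si](C)(C)CCOC(=O)/C(=C/[C@@H]1C=C(CO)CC[C@H]1C(C)C)COCc1ccc(OC)cc1 | intermediate
25 | 2-(trimethylsilyl)ethyl (2E)-2-(hydroxymethyl)-3-[(1S,6S)-3-(hydroxymethyl)-6-(propan-2-yl)cyclohex-2-en-1-yl]prop-2-enoate | C[Si](C)(C)CCOC(=O)/C(=C/[C@@H]1C=C(CO)CC[C@H]1C(C)C)CO | intermediate
26 | (2E)-2-(hydroxymethyl)-3-[(1S,6S)-3-(hydroxymethyl)-6-(propan-2-yl)cyclohex-2-en-1-yl]prop-2-enoic acid | OC(=O)/C(=C/[C@@H]1C=C(CO)CC[C@H]1C(C)C)CO | intermediate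
27 | 2-(trimethylsilyl)ethyl ester of the target at C12 | CC(C)[C@@H]1CC[C@](O)(COC(=O)/C(=C/[C@@H]2C=C(CO)CC[C@H]2C(C)C)CO)[C@H]2C(=O)OCC(C(=O)OCC[Si](C)(C)C)=C[C@@H]12 | intermediate
28 | CNP0361406.4 (1S,4R,5S,6R,1′S,6′S; E) | CC(C)[C@@H]1CC[C@](O)(COC(=O)/C(=C/[C@@H]2C=C(CO)CC[C@H]2C(C)C)CO)[C@H]2C(=O)OCC(C(=O)O)=C[C@@H]12 | target

## Step count and least certain steps

Total step count: 17. Longest linear sequence: 13 (steps 1–7, 10, 13–17; the lactone branch through steps 11 and 12 is one step shorter).

**Step 4 (key step).** The basic ylide may deprotonate the α-branched, β,γ-unsaturated ketone instead of adding. That would return ketone or move the exocyclic alkene into conjugation. Facial selectivity could also erode if the ring populates the conformer with C5–C7 pseudo-equatorial. The fallback sets out from 6 and returns at 9, using a less basic carbon nucleophile and an intramolecular etherification. (i-PrO)Me2SiCH2MgCl (with CeCl3) would add to the ketone on the same face to give the β-hydroxysilane F1. Oxidation of the C–Si bond (H2O2, KF, KHCO3) would give the diol F2. Selective sulfonylation of the primary hydroxyl would give the tosylate F3, and K2CO3 in methanol would close it to 9. The C4–O bond is never broken after the addition.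

**Step 16.** SN2 attack of a weakly nucleophilic, precious carboxylate at the neopentyl-type C13 may be slow. Conjugate attack on the 2-(acyloxymethyl)acrylate of ring B, or base-induced opening of the epoxide from C5, could then compete. The fallback sets out from 22 (and 26) and returns at 28, replacing the direct union by a relay through the diol.
- HCO2Cs with a little HCO2H (large excess of a small nucleophile) would open 22 to the formate F7.
- KHCO3 in methanol at 0 °C would free the diol F8.
- Acid 26 would be converted into the bis(tert-butyldimethylsilyl) ether acid F9 (silyl chloride and imidazole, then K2CO3 in aqueous methanol to free the carboxyl).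
- Yamaguchi esterification of the primary hydroxyl of F8 with F9 would give the protected ester F10.
- (Me2N)3S+ Me3SiF2− would remove all three silyl groups to give 28.

**Step 13.** The thiohydroxamate ester of the hindered acid may form slowly. Thiyl radicals may also abstract the doubly allylic hydrogen on C6′ of the product, which would shift the alkenes or epimerise C6′. The fallback sets out from 19 and returns at 24 by a polar, syn decarboxylation.
- LiBr and acetic acid would open the epoxide at C13 to the bromohydrin acid F4.
- Benzenesulfonyl chloride in pyridine would close the cis β-hydroxy acid to the β-lactone F5.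
- Heating in toluene would extrude CO2 stereospecifically to the allylic bromide F6.
- NaHCO3 in aqueous DMSO would hydrolyse F6 to 24.

**Step 12.** Enolisation at C5 of the activated acyl intermediate could epimerise the ring fusion or open the epoxide by E1cB, and intermolecular esterification could compete with the seven-membered closure. The fallback sets out from 20 and returns at 22 without new compounds. A Mitsunobu lactonisation (PPh3, diisopropyl azodicarboxylate, high dilution) activates O9–H instead of the carboxyl, so C7 stays a non-enolisable carboxylate and ring B closes by SN2 displacement at the primary allylic C9.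

## Further compounds

F1 | step 4 | β-hydroxysilane: adduct of 6 with the (isopropoxydimethylsilyl)methyl group at C4 (OH cis to C7) | CC(C)[C@@H]1CC[C@](O)(C[Si](C)(C)OC(C)C)[C@H]2C(=C)C[C@@H]12
F2 | step 4 | diol: C4–OH and C13–OH on the methylenecyclobutane skeleton of 6 | CC(C)[C@@H]1CC[C@](O)(CO)[C@H]2C(=C)C[C@@H]12
F3 | step 4 | primary 4-methylbenzenesulfonate of F2 | CC(C)[C@@H]1CC[C@](O)(COS(=O)(=O)c3ccc(C)cc3)[C@H]2C(=C)C[C@@H]12
F4 | step 13 | bromohydrin acid from 19 (C13–Br, C4–OH) | CC(C)[C@@H]1CC[C@](O)(CBr)[C@@H](C(=O)O)[C@H]1/C=C(\COCc2ccc(OC)cc2)C(=O)OCC[Si](C)(C)C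
F5 | step 13 | cis-fused β-lactone (C4–O–C7) with bromomethyl on C4 | CC(C)[C@@H]1CC[C@@]2(CBr)OC(=O)[C@H]2[C@H]1/C=C(\COCc3ccc(OC)cc3)C(=O)OCC[Si](C)(C)C
F6 | step 13 | allylic bromide: 24 with Br in place of OH at C13′ | C[Si](C)(C)CCOC(=O)/C(=C/[C@@H]1C=C(CBr)CC[C@H]1C(C)C)COCc1ccc(OC)cc1
F7 | step 16 | C13 formate of the diol lactone (C4–OH free) | CC(C)[C@@H]1CC[C@](O)(COC=O)[C@H]2C(=O)OCC(C(=O)OCC[Si](C)(C)C)=C[C@@H]12
F8 | step 16 | diol lactone (C4–OH, C13–OH; 2-(trimethylsilyl)ethyl ester at C12) | CC(C)[C@@H]1CC[C@](O)(CO)[C@H]2C(=O)OCC(C(=O)OCC[Si](C)(C)C)=C[C@@H]12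
F9 | step 16 | bis(tert-butyldimethylsilyl) ether of acid 26 | OC(=O)/C(=C/[C@@H]1C=C(CO[Si](C)(C)C(C)(C)C)CC[C@H]1C(C)C)CO[Si](C)(C)C(C)(C)C
F10 | step 16 | bis(tert-butyldimethylsilyl) ether of 27 | CC(C)[C@@H]1CC[C@](O)(COC(=O)/C(=C/[C@@H]2C=C(CO[Si](C)(C)C(C)(C)C)CC[C@H]2C(C)C)CO[Si](C)(C)C(C)(C)C)[C@H]2C(=O)OCC(C(=O)OCC[Si](C)(C)C)=C[C@@H]12
F0 | step 12 | none | none
A1 | alternative 1 | tert-butyl(dimethyl){[(2E)-4-{[(4-methoxyphenyl)methoxy]methyl}penta-2,4-dien-1-yl]oxy}silane (diene) | C=C(COCc1ccc(OC)cc1)/C=C/CO[Si](C)(C)C(C)(C)C
A2 | alternative 1 | cis (endo) 2,2,2-trifluoroethyl cyclohex-3-ene-1-carboxylate with CH2O-4-methoxybenzyl on C4 and CH2OSi(t-Bu)Me2 on C6 | O=C(OCC(F)(F)F)[C@H]1CCC(COCc2ccc(OC)cc2)=C[C@H]1CO[Si](C)(C)C(C)(C)C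
A3 | alternative 2 | ring A acid with exocyclic C4=C13 alkene, CO2H on C5 and CH2OSi(t-Bu)Me2 on C6 | CC(C)[C@@H]1CCC(=C)[C@@H](C(=O)O)[C@H]1CO[Si](C)(C)C(C)(C)C
A4 | alternative 2 | cis-fused β-lactone with iodomethyl on C4 | CC(C)[C@@H]1CC[C@@]2(CI)OC(=O)[C@H]2[C@H]1CO[Si](C)(C)C(C)(C)C
A5 | alternative 3 | spiro-epoxide with vinyl on C6 and 2-{[2-(trimethylsilyl)ethoxy]carbonyl}prop-2-en-1-yl ester on C7 | CC(C)[C@@H]1CC[C@]2(CO2)[C@@H](C(=O)OCC(=C)C(=O)OCC[Si](C)(C)C)[C@H]1C=C
A6 | alternative 3 | bicyclic oxepinone lactone with spiro-epoxide and 2-(trimethylsilyl)ethyl ester (identical with 22) | CC(C)[C@@H]1CC[C@]2(CO2)[C@H]3C(=O)OCC(C(=O)OCC[Si](C)(C)C)=C[C@@H]13
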